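**Retrosynthetic overview**

1. Feature: the dihydrofuran ring is numbered O1, C2, C3, C3a, C7a, with C9 the CH2OH carbon, ring A the guaiacyl group on C2 and ring B the benzo ring. C3 carries both C3a and C9. Putting C9 back between C3 and C3a expands the five-membered ring to the pyranone of a flavanone, whose only stereocentre is C2.
2. Late disconnections: the C5–vinyl bond of the stilbene (Heck, aryl bromide plus 3,5-bis(silyloxy)styrene) and the C9 alcohol (from a methyl ester).
3. Key disconnection: C3–C3a, made by a 1,2-shift of ring B induced by trivalent iodine. This contracts a (2R)-6-bromo-8-methoxyflavanone, and C2 directs C3 to the trans arrangement.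
4. The flavanone comes from 6-bromo-8-methoxychromone and a mesyl-protected guaiacylboronic acid by rhodium/chiral diene 1,4-addition, which sets C2. The chromone comes from 2'-hydroxy-3'-methoxyacetophenone.
5. Ring order: the pyranone is closed in step 2 and contracted to the dihydrofuran in step 6. All three arenes are bought.

Key step: step 6

Assumption: the sense of induction of (R,R)-Ph-bod* on the chromone is taken to parallel its behaviour with 2-cyclohexenone, which maps onto 2R here. If a first run shows the opposite sense, the equally available (S,S)-ligand is used and nothing else changes.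

**Route**

Step 1
Reactants: 1 1-(2-hydroxy-3-methoxyphenyl)ethanone
Product: 2 1-(5-bromo-2-hydroxy-3-methoxyphenyl)ethanone
Conditions: NBS (1.05 equiv), MeCN, 0 °C → rt
Reagents that add atoms: N-bromosuccinimide, O=C1CCC(=O)N1Br
Why: Electrophilic aromatic bromination: the phenol directs to its only free activated position, C5 (para to OH, meta to acetyl, both ortho positions occupied), and NBS in MeCN without acid or light should leave the methyl ketone untouched.

Step 2
Reactants: 2 1-(5-bromo-2-hydroxy-3-methoxyphenyl)ethanone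
Product: 4 6-bromo-8-methoxy-4H-chromen-4-one, via enaminone 3 (not isolated)
Conditions: Me2NCH(OMe)2 (2 equiv), toluene, 100 °C; evaporate; conc. HCl, CH2Cl2, 40 °C
Reagents that add atoms: N,N-dimethylformamide dimethyl acetal, COC(OC)N(C)C
Why: Enaminone chromone synthesis: the methyl ketone condenses with the formamide acetal, and acid then lets the phenol add to the β-carbon and expel dimethylamine (addition–elimination closing the pyranone at O1–C2), which the aryl bromide and methyl ether tolerate.

Step 3
Reactants: 5 2-methoxy-4-(4,4,5,5-tetramethyl-1,3,2-dioxaborolan-2-yl)phenol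
Product: 6 2-methoxy-4-(4,4,5,5-tetramethyl-1,3,2-dioxaborolan-2-yl)phenyl methanesulfonate
Conditions: MsCl (1.2 equiv), Et3N (1.5 equiv), CH2Cl2, 0 °C
Reagents that add atoms: methanesulfonyl chloride, CS(=O)(=O)Cl
Why: Sulfonylation of a phenol, which turns the para oxygen of ring A from a donor into an acceptor that withstands the acid, oxidant, hydride and palladium of the later steps, while the boronic ester is inert.

Step 4
Reactants: 6 2-methoxy-4-(4,4,5,5-tetramethyl-1,3,2-dioxaborolan-2-yl)phenyl methanesulfonate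
Product: 7 [3-methoxy-4-(methylsulfonyloxy)phenyl]boronic acid
Conditions: NaIO4 (3 equiv), NH4OAc (3 equiv), acetone/H2O 1:1, rt
Reagents that add atoms: water, O
Why: Oxidative deprotection of a pinacol boronate: periodate glycol cleavage destroys the liberated pinacol and so pulls the hydrolysis to the free boronic acid, the boron partner that transmetalates to rhodium most readily under nearly neutral conditions.

Step 5
Reactants: 4 6-bromo-8-methoxy-4H-chromen-4-one; 7 [3-methoxy-4-(methylsulfonyloxy)phenyl]boronic acid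
Product: 8 (2R)-6-bromo-8-methoxy-2-[3-methoxy-4-(methylsulfonyloxy)phenyl]chroman-4-one
Conditions: [RhCl(C2H4)2]2 (2.5 mol %), (1R,4R)-2,5-diphenylbicyclo[2.2.2]octa-2,5-diene [(R,R)-Ph-bod*, 5.5 mol %], aq KOH (0.2 equiv), 7 (2.5 equiv), toluene/H2O 10:1, 40 °C
Reagents that add atoms: none
Why: Hayashi–Miyaura asymmetric 1,4-addition, known for chromones: the aryl–rhodium species from transmetalation inserts the C2=C3 bond on the face left open by the C2-symmetric diene, so the ligand sets C2 as R, protonolysis of the oxa-π-allyl rhodium frees the flavanone, the small amount of base and mild temperature hold back retro-oxa-Michael racemisation, and monovalent rhodium touches neither the C–Br bond nor the mesylate.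

Step 6
Reactants: 8 (2R)-6-bromo-8-methoxy-2-[3-methoxy-4-(methylsulfonyloxy)phenyl]chroman-4-one
Product: 11 methyl (2R,3R)-5-bromo-7-methoxy-2-[3-methoxy-4-(methylsulfonyloxy)phenyl]-2,3-dihydro-1-benzofuran-3-carboxylate (2,3-trans), via methyl enol ether 9 (not isolated), via iodanyl ketal 10 (not isolated)
Conditions: PhI(OAc)2 (1.3 equiv), conc. H2SO4 (1 equiv), HC(OMe)3, 0 °C → rt
Reagents that add atoms: trimethyl orthoformate, COC(OC)OC
Why: Acid and HC(OMe)3 convert ketone 8 into enol ether 9, whose C3 attacks the trivalent iodine of PhI(OAc)2 on the face anti to ring A while methanol adds to C9 (the flavanone C4), giving the diequatorial 2,3-trans iodanyl ketal 10. In 10 the equatorial C3–iodine bond is antiperiplanar to the C9–C3a ring bond, so ring B, pushed by the two methoxy groups on C9 and by its ortho oxygen O1, bridges to C3 (3-exo-tet attack of the ipso carbon, phenonium-like) as PhI leaves, the C9–C3a bond breaks, and the dimethoxycarbenium ion gives up one O-methyl group to acetate to leave the ester. The closest known reaction type is the oxidative ring contraction of flavanones, and the related aryl ketone to arylacetate shift, with trivalent iodine or Tl(NO3)3 in trimethyl orthoformate. The dihydrofuran therefore arises by contraction of the pyranone and not by an end-to-end cyclisation. C3 is set by substrate control, since anti iodination followed by inversion during the shift places CO2Me trans to ring A, C2 is not touched, and trans is also the more stable isomer. The step needs the shift of ring B to outrun the shift of ring A (towards an isoflavone) and loss of the C2 proton (towards a flavone); the para mesyloxy group makes ring A a poor migrating group and a poor stabiliser of charge at C2, and its equatorial C2–aryl bond is gauche, not anti, to the C3–iodine bond.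

Step 7
Reactants: 11 methyl (2R,3R)-5-bromo-7-methoxy-2-[3-methoxy-4-(methylsulfonyloxy)phenyl]-2,3-dihydro-1-benzofuran-3-carboxylate
Product: 12 4-[(2R,3S)-5-bromo-3-(hydroxymethyl)-7-methoxy-2,3-dihydro-1-benzofuran-2-yl]-2-methoxyphenyl methanesulfonate
Conditions: LiBH4 (3 equiv), THF, 0 °C → rt; H2O
Reagents that add atoms: none
Why: Chemoselective ester reduction with LiBH4, which attacks neither the aryl mesylate nor the aryl bromide and is too weakly basic to disturb C2 or the already more stable trans C3 (the descriptor changes to S only through the priority rules).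

Step 8
Reactants: 12 4-[(2R,3S)-5-bromo-3-(hydroxymethyl)-7-methoxy-2,3-dihydro-1-benzofuran-2-yl]-2-methoxyphenyl methanesulfonate
Product: 13 4-[(2R,3S)-5-bromo-3-[(tert-butyldimethylsilyloxy)methyl]-7-methoxy-2,3-dihydro-1-benzofuran-2-yl]-2-methoxyphenyl methanesulfonate
Conditions: TBSCl (1.3 equiv), imidazole (2.5 equiv), CH2Cl2, rt
Reagents that add atoms: tert-butyldimethylsilyl chloride, CC(C)(C)[Si](C)(C)Cl
Why: Standard silylation of a primary alcohol, placed here so that no alkoxide is present to capture sulfene in step 12 and so that all silyl groups fall together at the end.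

Step 9
Reactants: 14 3,5-dihydroxybenzaldehyde
Product: 15 3,5-bis(tert-butyldimethylsilyloxy)benzaldehyde
Conditions: TBSCl (2.5 equiv), imidazole (5 equiv), DMF, rt
Reagents that add atoms: tert-butyldimethylsilyl chloride, CC(C)(C)[Si](C)(C)Cl
Why: Standard silylation of both phenols, giving protection that survives ylide and amine-base Heck conditions and is removed by fluoride.

Step 10
Reactants: 15 3,5-bis(tert-butyldimethylsilyloxy)benzaldehyde
Product: 16 3,5-bis(tert-butyldimethylsilyloxy)styrene
Conditions: MePPh3Br (1.3 equiv), n-BuLi (1.25 equiv), THF, 0 °C; then 15, 0 °C → rt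
Reagents that add atoms: methyltriphenylphosphonium bromide, C[P+](c1ccccc1)(c1ccccc1)c1ccccc1.[Br-]
Why: Wittig methylenation with the preformed non-stabilised ylide, which consumes the aldehyde far faster than it could attack the aryl silyl ethers.

Step 11
Reactants: 13 4-[(2R,3S)-5-bromo-3-[(tert-butyldimethylsilyloxy)methyl]-7-methoxy-2,3-dihydro-1-benzofuran-2-yl]-2-methoxyphenyl methanesulfonate; 16 3,5-bis(tert-butyldimethylsilyloxy)styrene
Product: 17 4-[(2R,3S)-5-[(E)-2-[3,5-bis(tert-butyldimethylsilyloxy)phenyl]ethenyl]-3-[(tert-butyldimethylsilyloxy)methyl]-7-methoxy-2,3-dihydro-1-benzofuran-2-yl]-2-methoxyphenyl methanesulfonate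
Conditions: Pd2(dba)3 (2.5 mol %), [HP(t-Bu)3]BF4 (10 mol %), Cy2NMe (1.5 equiv), 16 (1.3 equiv), dioxane, 60 °C
Reagents that add atoms: none
Why: Mizoroki–Heck reaction: zerovalent palladium bearing P(t-Bu)3 inserts into the C5–Br bond but not into the far less reactive aryl mesylate C–O bond, carbopalladation at the terminal carbon of 16 and syn β-hydride elimination give the E-stilbene, and the hindered amine base spares the aryl silyl ethers.

Step 12
Reactants: 17 4-[(2R,3S)-5-[(E)-2-[3,5-bis(tert-butyldimethylsilyloxy)phenyl]ethenyl]-3-[(tert-butyldimethylsilyloxy)methyl]-7-methoxy-2,3-dihydro-1-benzofuran-2-yl]-2-methoxyphenyl methanesulfonate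
Product: 18 4-[(2R,3S)-5-[(E)-2-[3,5-bis(tert-butyldimethylsilyloxy)phenyl]ethenyl]-3-[(tert-butyldimethylsilyloxy)methyl]-7-methoxy-2,3-dihydro-1-benzofuran-2-yl]-2-methoxyphenol
Conditions: LiN(i-Pr)2 (3 equiv), THF, −78 → 0 °C; AcOH quench
Reagents that add atoms: none
Why: Amide-base cleavage of an aryl mesylate by an E1cB path: the S-methyl group is by far the most acidic site, its anion expels the phenoxide and sulfene, which the excess amide traps, so that the silyl ethers, the stilbene and both stereocentres are left alone at low temperature.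

Step 13
Reactants: 18 4-[(2R,3S)-5-[(E)-2-[3,5-bis(tert-butyldimethylsilyloxy)phenyl]ethenyl]-3-[(tert-butyldimethylsilyloxy)methyl]-7-methoxy-2,3-dihydro-1-benzofuran-2-yl]-2-methoxyphenol
Product: 19 gnetofuran A, 5-[(E)-2-[(2R,3S)-2-(4-hydroxy-3-methoxyphenyl)-3-(hydroxymethyl)-7-methoxy-2,3-dihydro-1-benzofuran-5-yl]ethenyl]benzene-1,3-diol
Conditions: Bu4NF (4 equiv), AcOH (4 equiv), THF, 0 °C → rt, argon
Reagents that add atoms: none
Why: Fluoride-induced desilylation of the two aryl and one alkyl silyl ethers, buffered with AcOH so that the para-phenoxide of ring A cannot open the C2–O1 bond through a quinone methide and C2 and C3 stay as set.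

**Compound list**

1 | 1-(2-hydroxy-3-methoxyphenyl)ethanone | CC(=O)c1cccc(OC)c1O | starting material
2 | 1-(5-bromo-2-hydroxy-3-methoxyphenyl)ethanone | CC(=O)c1cc(Br)cc(OC)c1O | intermediate
3 | (E)-1-(5-bromo-2-hydroxy-3-methoxyphenyl)-3-(dimethylamino)prop-2-en-1-one | CN(C)/C=C/C(=O)c1cc(Br)cc(OC)c1O | intermediate
4 | 6-bromo-8-methoxy-4H-chromen-4-one | COc1cc(Br)cc2c(=O)ccoc12 | intermediate
5 | 2-methoxy-4-(4,4,5,5-tetramethyl-1,3,2-dioxaborolan-2-yl)phenol | COc1cc(B2OC(C)(C)C(C)(C)O2)ccc1O | starting material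
6 | 2-methoxy-4-(4,4,5,5-tetramethyl-1,3,2-dioxaborolan-2-yl)phenyl methanesulfonate | COc1cc(B2OC(C)(C)C(C)(C)O2)ccc1OS(C)(=O)=O | intermediate
7 | [3-methoxy-4-(methylsulfonyloxy)phenyl]boronic acid | COc1cc(B(O)O)ccc1OS(C)(=O)=O | intermediate
8 | (2R)-6-bromo-8-methoxy-2-[3-methoxy-4-(methylsulfonyloxy)phenyl]chroman-4-one | COc1cc([C@@H]2Oc3c(OC)cc(Br)cc3C(=O)C2)ccc1OS(C)(=O)=O | intermediate
9 | (2R)-6-bromo-4,8-dimethoxy-2-[3-methoxy-4-(methylsulfonyloxy)phenyl]-2H-chromene | COc1cc([C@@H]2Oc3c(OC)cc(Br)cc3C(OC)=C2)ccc1OS(C)(=O)=O | intermediate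
10 | 2,3-trans-3-[acetoxy(phenyl)-λ3-iodanyl]-6-bromo-4,4,8-trimethoxy-2-[3-methoxy-4-(methylsulfonyloxy)phenyl]chromane, (2S,3S) by the priority rules, C2 spatially as in 8 | COc1cc([C@@H]2Oc3c(OC)cc(Br)cc3C(OC)(OC)[C@H]2I(OC(C)=O)c2ccccc2)ccc1OS(C)(=O)=O | intermediate
11 | methyl (2R,3R)-5-bromo-7-methoxy-2-[3-methoxy-4-(methylsulfonyloxy)phenyl]-2,3-dihydro-1-benzofuran-3-carboxylate (trans) | COc1cc([C@@H]2Oc3c(OC)cc(Br)cc3[C@H]2C(=O)OC)ccc1OS(C)(=O)=O | intermediate
12 | 4-[(2R,3S)-5-bromo-3-(hydroxymethyl)-7-methoxy-2,3-dihydro-1-benzofuran-2-yl]-2-methoxyphenyl methanesulfonate | COc1cc([C@@H]2Oc3c(OC)cc(Br)cc3[C@H]2CO)ccc1OS(C)(=O)=O | intermediate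
13 | 4-[(2R,3S)-5-bromo-3-[(tert-butyldimethylsilyloxy)methyl]-7-methoxy-2,3-dihydro-1-benzofuran-2-yl]-2-methoxyphenyl methanesulfonate | COc1cc([C@@H]2Oc3c(OC)cc(Br)cc3[C@H]2CO[Si](C)(C)C(C)(C)C)ccc1OS(C)(=O)=O | intermediate
14 | 3,5-dihydroxybenzaldehyde | O=Cc1cc(O)cc(O)c1 | starting material
15 | 3,5-bis(tert-butyldimethylsilyloxy)benzaldehyde | O=Cc1cc(O[Si](C)(C)C(C)(C)C)cc(O[Si](C)(C)C(C)(C)C)c1 | intermediate
16 | 3,5-bis(tert-butyldimethylsilyloxy)styrene | C=Cc1cc(O[Si](C)(C)C(C)(C)C)cc(O[Si](C)(C)C(C)(C)C)c1 | intermediate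
17 | (2R,3S,E)-tris-TBS stilbene mesylate (name as in step 11) | COc1cc([C@@H]2Oc3c(OC)cc(/C=C/c4cc(O[Si](C)(C)C(C)(C)C)cc(O[Si](C)(C)C(C)(C)C)c4)cc3[C@H]2CO[Si](C)(C)C(C)(C)C)ccc1OS(C)(=O)=O | intermediate
18 | (2R,3S,E)-tris-TBS stilbene with free ring A phenol (name as in step 12) | COc1cc([C@@H]2Oc3c(OC)cc(/C=C/c4cc(O[Si](C)(C)C(C)(C)C)cc(O[Si](C)(C)C(C)(C)C)c4)cc3[C@H]2CO[Si](C)(C)C(C)(C)C)ccc1O | intermediate
19 | gnetofuran A, (2R,3S), E | COc1cc([C@@H]2Oc3c(OC)cc(/C=C/c4cc(O)cc(O)c4)cc3[C@H]2CO)ccc1O | target

**Step count**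

Total step count: 13.
Longest linear sequence: 9 steps (1, 2, 5, 6, 7, 8, 11, 12, 13).

**Steps most likely to fail**

Step 6. The shift of ring A or loss of the C2 proton may outrun the shift of ring B, solvent may displace the iodane, and acid-induced opening of the pyranone may erode C2.
- The fallback keeps the contraction but runs it through a ketene instead of a cation. It sets out from 8 and returns at 11.
- Enolisation of 8 with LiN(SiMe3)2 in THF at −78 °C is followed by acylation with 2,2,2-trifluoroethyl trifluoroacetate. At this temperature the endocyclic C2–O1 bond lies near the enolate plane and β-elimination is slow. This should give the 3-trifluoroacetyl flavanone F1.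
- Detrifluoroacetylative Regitz diazo transfer (MsN3, Et3N, H2O, MeCN) should give the 3-diazoflavanone F2.
- Irradiation at 365 nm in MeOH triggers a Wolff rearrangement in which only the acyl substituent, ring B, can migrate, giving the ring-contracted ketene F3.
- Methanol traps the ketene with protonation anti to ring A, mainly as the cis ester F4.
- Catalytic NaOMe in MeOH then epimerises C3 to the trans ester 11.

Step 5. Insertion of the pyrone-like C2=C3 bond may be sluggish, the boronic acid may protodeboronate, and the product may racemise by base-induced retro-oxa-Michael opening.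
- The fallback builds the flavanone as a racemate by aldol chemistry and resolves it. It sets out from 2 and returns at 8.
- Vanillin is mesylated (MsCl, Et3N, CH2Cl2) to 4-formyl-2-methoxyphenyl methanesulfonate F5.
- Claisen–Schmidt condensation of F5 with 2 under BF3·OEt2 in dioxane, base-free so that the mesylate is safe, should give the 2'-hydroxychalcone F6.
- NaOAc in refluxing EtOH closes F6 by oxa-Michael addition to the racemic flavanone F7.
- Kinetic resolution by Noyori asymmetric transfer hydrogenation [RuCl(p-cymene)((S,S)-TsDPEN), HCO2H/Et3N, EtOAc] is expected to reduce the 2S enantiomer to the cis-(2S,4S)-flavan-4-ol F8.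
- The unreacted (2R)-ketone 8 is separated by chromatography, at the cost of at most half of the material.

Step 12. Cleavage may be incomplete, or the amide base may attack elsewhere on the large late intermediate (silyl migration, metalation next to oxygen).
- The fallback moves the removal of the mesylate to a simple early intermediate and exchanges it for a silyl group. It sets out from 12 and returns at 19.
- Hydrolysis of 12 (KOH, MeOH/H2O, 60 °C, argon) should give the bromo phenol alcohol F9.
- TBSCl (2.5 equiv) and imidazole in DMF give the bis-silyl ether F10.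
- The Heck reaction of step 11 with 16 gives the tetrakis-silyl stilbene F11.
- Bu4NF/AcOH in THF releases 19 in one operation.

**Further compounds**

F1 | step 6 | 6-bromo-8-methoxy-2-[3-methoxy-4-(methylsulfonyloxy)phenyl]-3-(trifluoroacetyl)chroman-4-one, C2 as in 8, C3 not defined (enolised) | COc1cc([C@@H]2Oc3c(OC)cc(Br)cc3C(=O)C2C(=O)C(F)(F)F)ccc1OS(C)(=O)=O
F2 | step 6 | 6-bromo-3-diazo-8-methoxy-2-[3-methoxy-4-(methylsulfonyloxy)phenyl]chroman-4-one, C2 as in 8 | COc1cc([C@@H]2Oc3c(OC)cc(Br)cc3C(=O)C2=[N+]=[N-])ccc1OS(C)(=O)=O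
F3 | step 6 | 4-[5-bromo-7-methoxy-3-(oxomethylidene)-2,3-dihydro-1-benzofuran-2-yl]-2-methoxyphenyl methanesulfonate (ketene), C2 as in 8 | COc1cc([C@@H]2Oc3c(OC)cc(Br)cc3C2=C=O)ccc1OS(C)(=O)=O
F4 | step 6 | methyl (2R,3S)-5-bromo-7-methoxy-2-[3-methoxy-4-(methylsulfonyloxy)phenyl]-2,3-dihydro-1-benzofuran-3-carboxylate (cis) | COc1cc([C@@H]2Oc3c(OC)cc(Br)cc3[C@@H]2C(=O)OC)ccc1OS(C)(=O)=O
F5 | step 5 | 4-formyl-2-methoxyphenyl methanesulfonate | COc1cc(C=O)ccc1OS(C)(=O)=O
F6 | step 5 | 4-[(E)-3-(5-bromo-2-hydroxy-3-methoxyphenyl)-3-oxoprop-1-enyl]-2-methoxyphenyl methanesulfonate | COc1cc(/C=C/C(=O)c2cc(Br)cc(OC)c2O)ccc1OS(C)(=O)=O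
F7 | step 5 | racemic 6-bromo-8-methoxy-2-[3-methoxy-4-(methylsulfonyloxy)phenyl]chroman-4-one | COc1cc(C2Oc3c(OC)cc(Br)cc3C(=O)C2)ccc1OS(C)(=O)=O
F8 | step 5 | 4-[(2S,4S)-6-bromo-4-hydroxy-8-methoxychroman-2-yl]-2-methoxyphenyl methanesulfonate (cis) | COc1cc([C@H]2Oc3c(OC)cc(Br)cc3[C@@H](O)C2)ccc1OS(C)(=O)=O
F9 | step 12 | 4-[(2R,3S)-5-bromo-3-(hydroxymethyl)-7-methoxy-2,3-dihydro-1-benzofuran-2-yl]-2-methoxyphenol | COc1cc([C@@H]2Oc3c(OC)cc(Br)cc3[C@H]2CO)ccc1O
F10 | step 12 | (2R,3S)-5-bromo-2-[4-(tert-butyldimethylsilyloxy)-3-methoxyphenyl]-3-[(tert-butyldimethylsilyloxy)methyl]-7-methoxy-2,3-dihydro-1-benzofuran | COc1cc([C@@H]2Oc3c(OC)cc(Br)cc3[C@H]2CO[Si](C)(C)C(C)(C)C)ccc1O[Si](C)(C)C(C)(C)C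
F11 | step 12 | tetrakis(tert-butyldimethylsilyl) ether of gnetofuran A, (2R,3S), E | COc1cc([C@@H]2Oc3c(OC)cc(/C=C/c4cc(O[Si](C)(C)C(C)(C)C)cc(O[Si](C)(C)C(C)(C)C)c4)cc3[C@H]2CO[Si](C)(C)C(C)(C)C)ccc1O[Si](C)(C)C(C)(C)C
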